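With the ring numbered C1 (C=O), C2, C3 (bearing C7H2OH), C4, C5 (carbinols) and C6, the cyclohexenone is cut at C1–C2 and C4–C5 into a dihydroxyacetone-derived vinyl anion (C2=C3, with C4 and C7 as equivalent arms of one 1,3-dioxane) and a chiral (E)-3-alkoxyacryloyl chloride (C5–C6–C1). In one flask, acylation forms C1–C2; the cross-conjugated dienone is enolized to a 2-oxidohexatriene whose disrotatory 6π-electrocyclization forms C4–C5, and the enolate is allylated at C6. The step exploits the C1 enone flanked by the cis C4/C5 diol: both oxygens are outside (E) substituents on the triene termini, so closure must place them cis.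

Key step: step 4

Remark (assumption): the (1S) alcohol 5 is chosen on the assumption that the aryl group of the s-trans enol ether covers the face of C5 opposite to bond formation, which gives 5S; if the sense is found reversed, the (1R) alcohol is used with otherwise identical steps. Compounds 1 and 5 are taken as commercial.

Step 1
Reactants: 1 2,2-dimethyl-1,3-dioxan-5-one; 2 (bromomethyl)triphenylphosphonium bromide
Product: 4 5-(bromomethylidene)-2,2-dimethyl-1,3-dioxane, via bromomethylidene ylide 3 (not isolated)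
Conditions: KOtBu, THF, −78 °C to rt
Reagents that add atoms: none
Why: Wittig olefination of the ketone with the bromo ylide should give the vinyl bromide; the ketone is symmetric, so no alkene isomers and no stereocenter arise.

Step 2
Reactants: 5 (1S)-1-(2,4,6-triisopropylphenyl)ethanol; 6 methyl propiolate
Product: 7 methyl (2E)-3-[(1S)-1-(2,4,6-triisopropylphenyl)ethoxy]prop-2-enoate
Conditions: PMe3 (10 mol %), CH2Cl2, 0 °C to rt
Reagents that add atoms: none
Why: phosphine-catalysed oxa-Michael addition of the alcohol to the propiolate should give the (E)-β-alkoxyacrylate; the carbinol center is not touched.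

Step 3
Reactants: 7 methyl (2E)-3-[(1S)-1-(2,4,6-triisopropylphenyl)ethoxy]prop-2-enoate
Product: 8 (2E)-3-[(1S)-1-(2,4,6-triisopropylphenyl)ethoxy]prop-2-enoic acid
Conditions: LiOH, THF/MeOH/H2O, rt; then 1 M HCl to pH 4, 0 °C
Reagents that add atoms: lithium hydroxide, [Li+].[OH-]
Why: saponification of the methyl ester, with a cold and only weakly acidic work-up so that the acid-labile benzylic enol ether survives.

Step 4
Reactants: 4 5-(bromomethylidene)-2,2-dimethyl-1,3-dioxane; 8 (2E)-3-[(1S)-1-(2,4,6-triisopropylphenyl)ethoxy]prop-2-enoic acid; 9 allyl bromide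
Product: 15 (7S,8S,8aR)-2,2-dimethyl-7-(prop-2-en-1-yl)-8-[(1S)-1-(2,4,6-triisopropylphenyl)ethoxy]-4,7,8,8a-tetrahydro-1,3-benzodioxin-6-one, via acid chloride 10 (not isolated), via vinyllithium 11 (not isolated), via dienone 12 (not isolated), via potassium trienolate 13 (not isolated), via potassium dienolate 14 (not isolated)
Conditions: 8, 1-chloro-N,N,2-trimethylprop-1-en-1-amine, THF, 0 °C; 4, t-BuLi (2 equiv), Et2O, −78 °C, then added to the acid chloride at −100 °C; KN(SiMe3)2 (1.2 equiv), −78 to −30 °C; 9, −78 to −40 °C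
Reagents that add atoms: none
Why: Proposed new method: vinyllithium 11 displaces chloride from acid chloride 10 (C1–C2) to give the cross-conjugated dienone 12, the silylamide removes a γ-hydrogen from a dioxane CH2 to give the 2-oxidohexatriene 13, this closes by thermal disrotatory 6π-electrocyclization (C4–C5) to the C1/C6 enolate 14, and 14 is allylated at C6; the closest known reaction types are ketone synthesis from an acid chloride plus an organolithium and the oxyanion-accelerated hexatriene-to-cyclohexadiene electrocyclization of trienolates, which have not been run as one sequence on a dioxanylidene ketone. The carbocycle (C1–C6) closes in the 6π-electrocyclic disrotatory mode. C4 and C5 come out cis because both oxygens are outside substituents of the triene termini: the C3=C4 enol ether is held E by the dioxine ring and the C5=C6 enol ether is E from step 2. Their absolute sense (4R,5S) is set by the (1S)-arylethyl ether on O5, whose aryl group shields one face of the C5 terminus and so fixes the direction of disrotation, and C6 (S) is set by allylation of 14 anti to that ether. The step needs γ-enolization with C3 cis to C6 and no second addition of 11: C6 is vinylic so only γ-hydrogens are acidic, deprotonation by the silylamide is reversible so only the closable enolate isomer is drained, and inverse addition at −100 °C to a ketone deactivated as a vinylogous ester limits over-addition.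

Step 5
Reactants: 15 (7S,8S,8aR)-2,2-dimethyl-7-(prop-2-en-1-yl)-8-[(1S)-1-(2,4,6-triisopropylphenyl)ethoxy]-4,7,8,8a-tetrahydro-1,3-benzodioxin-6-one; 16 tert-butyl methacrylate
Product: 17 tert-butyl (2E)-4-{(7S,8S,8aR)-2,2-dimethyl-6-oxo-8-[(1S)-1-(2,4,6-triisopropylphenyl)ethoxy]-4,7,8,8a-tetrahydro-1,3-benzodioxin-7-yl}-2-methylbut-2-enoate
Conditions: second-generation Hoveyda–Grubbs catalyst [RuCl2(H2IMes)(=CH–C6H4–2-OiPr)] (5 mol %), 16 (10 equiv), CH2Cl2, 40 °C
Reagents that add atoms: none
Why: olefin cross-metathesis of the terminal allyl group with the 1,1-disubstituted acrylate should give the E trisubstituted enoate under thermodynamic control, the trisubstituted ring enone being inert.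

Step 6
Reactants: 17 tert-butyl (2E)-4-{(7S,8S,8aR)-2,2-dimethyl-6-oxo-8-[(1S)-1-(2,4,6-triisopropylphenyl)ethoxy]-4,7,8,8a-tetrahydro-1,3-benzodioxin-7-yl}-2-methylbut-2-enoate
Product: 18 tert-butyl (2E)-4-{(7S,8S,8aR)-5-iodo-2,2-dimethyl-6-oxo-8-[(1S)-1-(2,4,6-triisopropylphenyl)ethoxy]-4,7,8,8a-tetrahydro-1,3-benzodioxin-7-yl}-2-methylbut-2-enoate
Conditions: I2, pyridine, DMAP (cat.), CH2Cl2, rt, dark
Reagents that add atoms: iodine, [I][I]
Why: α-iodination of the enone by conjugate addition of the nitrogen base, iodination of the enolate and elimination; C2 is the only enone α-CH and the side-chain enoate should not react.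

Step 7
Reactants: 19 (2R)-2-methyloxirane; 20 but-3-en-1-ylmagnesium bromide
Product: 21 (2R)-hept-6-en-2-ol
Conditions: CuI (5 mol %), THF, −30 °C; aq. NH4Cl
Reagents that add atoms: none
Why: copper-catalysed Grignard opening of the epoxide at its unsubstituted carbon leaves the stereocenter untouched, so the (R) epoxide gives the (R) alcohol.

Step 8
Reactants: 21 (2R)-hept-6-en-2-ol; 22 4,4,5,5-tetramethyl-2-vinyl-1,3,2-dioxaborolane
Product: 23 (2R,6E)-7-(4,4,5,5-tetramethyl-1,3,2-dioxaborolan-2-yl)hept-6-en-2-ol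
Conditions: second-generation Grubbs catalyst [RuCl2(H2IMes)(PCy3)(=CHPh)] (5 mol %), CH2Cl2, 40 °C
Reagents that add atoms: none
Why: olefin cross-metathesis with the vinylboronate should give the E alkenylboronate, and the free hydroxyl is tolerated.

Step 9
Reactants: 18 tert-butyl (2E)-4-{(7S,8S,8aR)-5-iodo-2,2-dimethyl-6-oxo-8-[(1S)-1-(2,4,6-triisopropylphenyl)ethoxy]-4,7,8,8a-tetrahydro-1,3-benzodioxin-7-yl}-2-methylbut-2-enoate; 23 (2R,6E)-7-(4,4,5,5-tetramethyl-1,3,2-dioxaborolan-2-yl)hept-6-en-2-ol
Product: 24 tert-butyl (2E)-4-{(7S,8S,8aR)-5-[(1E,6R)-6-hydroxyhept-1-en-1-yl]-2,2-dimethyl-6-oxo-8-[(1S)-1-(2,4,6-triisopropylphenyl)ethoxy]-4,7,8,8a-tetrahydro-1,3-benzodioxin-7-yl}-2-methylbut-2-enoate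
Conditions: PdCl2(PhCN)2 (5 mol %), AsPh3 (10 mol %), Ag2O, THF/H2O (8:1), rt
Reagents that add atoms: none
Why: Suzuki–Miyaura coupling of the α-iodoenone with the alkenylboronate proceeds with retention of both alkene geometries, and silver oxide activates boron at room temperature without a soluble strong base that could eliminate the C5 ether.

Step 10
Reactants: 24 tert-butyl (2E)-4-{(7S,8S,8aR)-5-[(1E,6R)-6-hydroxyhept-1-en-1-yl]-2,2-dimethyl-6-oxo-8-[(1S)-1-(2,4,6-triisopropylphenyl)ethoxy]-4,7,8,8a-tetrahydro-1,3-benzodioxin-7-yl}-2-methylbut-2-enoate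
Product: 25 pestallic acid O
Conditions: CF3CO2H/H2O/CH2Cl2 (4:1:5), 0 °C to rt
Reagents that add atoms: none
Why: acid should cleave in one operation the tert-butyl ester (loss of 2-methylpropene), the acetonide (hydrolysis) and the benzylic arylethyl ether (ionization at the auxiliary carbon, so the C5–O bond and its configuration stay), while C6, α to the ketone, remains in the trans arrangement to O5.

Compound list
1 | 2,2-dimethyl-1,3-dioxan-5-one | CC1(C)OCC(=O)CO1 | starting material
2 | (bromomethyl)triphenylphosphonium bromide | BrC[P+](c1ccccc1)(c1ccccc1)c1ccccc1.[Br-] | starting material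
3 | (bromomethylidene)triphenylphosphorane | BrC=P(c1ccccc1)(c1ccccc1)c1ccccc1 | intermediate (not isolated)
4 | 5-(bromomethylidene)-2,2-dimethyl-1,3-dioxane | CC1(C)OCC(=CBr)CO1 | intermediate
5 | (1S)-1-(2,4,6-triisopropylphenyl)ethanol | C[C@H](O)c1c(C(C)C)cc(C(C)C)cc1C(C)C | starting material
6 | methyl propiolate | C#CC(=O)OC | starting material
7 | methyl (2E)-3-[(1S)-1-(2,4,6-triisopropylphenyl)ethoxy]prop-2-enoate | COC(=O)/C=C/O[C@@H](C)c1c(C(C)C)cc(C(C)C)cc1C(C)C | intermediate
8 | (2E)-3-[(1S)-1-(2,4,6-triisopropylphenyl)ethoxy]prop-2-enoic acid | OC(=O)/C=C/O[C@@H](C)c1c(C(C)C)cc(C(C)C)cc1C(C)C | intermediate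
9 | allyl bromide (3-bromoprop-1-ene) | C=CCBr | starting material
10 | (2E)-3-[(1S)-1-(2,4,6-triisopropylphenyl)ethoxy]prop-2-enoyl chloride | ClC(=O)/C=C/O[C@@H](C)c1c(C(C)C)cc(C(C)C)cc1C(C)C | intermediate (not isolated)
11 | [(2,2-dimethyl-1,3-dioxan-5-ylidene)methyl]lithium | [Li]C=C1COC(C)(C)OC1 | intermediate (not isolated)
12 | (3E)-1-(2,2-dimethyl-1,3-dioxan-5-ylidene)-4-[(1S)-1-(2,4,6-triisopropylphenyl)ethoxy]but-3-en-2-one | O=C(C=C1COC(C)(C)OC1)/C=C/O[C@@H](C)c2c(C(C)C)cc(C(C)C)cc2C(C)C | intermediate (not isolated)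
13 | potassium (1E,3E)-1-(2,2-dimethyl-4H-1,3-dioxin-5-yl)-4-[(1S)-1-(2,4,6-triisopropylphenyl)ethoxy]buta-1,3-dien-2-olate (dioxinyl cis to the alkoxyvinyl arm) | [K+].[O-]/C(/C=C/O[C@@H](C)c1c(C(C)C)cc(C(C)C)cc1C(C)C)=C/C2=COC(C)(C)OC2 | intermediate (not isolated)
14 | potassium (8S,8aR)-2,2-dimethyl-8-[(1S)-1-(2,4,6-triisopropylphenyl)ethoxy]-8,8a-dihydro-4H-1,3-benzodioxin-6-olate | C1=C([O-])C=C2COC(C)(C)O[C@H]2[C@H]1O[C@@H](C)c3c(C(C)C)cc(C(C)C)cc3C(C)C.[K+] | intermediate (not isolated)
15 | (7S,8S,8aR)-2,2-dimethyl-7-(prop-2-en-1-yl)-8-[(1S)-1-(2,4,6-triisopropylphenyl)ethoxy]-4,7,8,8a-tetrahydro-1,3-benzodioxin-6-one (target numbering: C4 R, C5 S, C6 S) | C=CC[C@@H]1C(=O)C=C2COC(C)(C)O[C@H]2[C@H]1O[C@@H](C)c3c(C(C)C)cc(C(C)C)cc3C(C)C | intermediate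
16 | tert-butyl methacrylate | CC(=C)C(=O)OC(C)(C)C | starting material
17 | tert-butyl (2E)-4-{(7S,8S,8aR)-2,2-dimethyl-6-oxo-8-[(1S)-1-(2,4,6-triisopropylphenyl)ethoxy]-4,7,8,8a-tetrahydro-1,3-benzodioxin-7-yl}-2-methylbut-2-enoate | C/C(=C\C[C@@H]1C(=O)C=C2COC(C)(C)O[C@H]2[C@H]1O[C@@H](C)c3c(C(C)C)cc(C(C)C)cc3C(C)C)C(=O)OC(C)(C)C | intermediate
18 | tert-butyl (2E)-4-{(7S,8S,8aR)-5-iodo-2,2-dimethyl-6-oxo-8-[(1S)-1-(2,4,6-triisopropylphenyl)ethoxy]-4,7,8,8a-tetrahydro-1,3-benzodioxin-7-yl}-2-methylbut-2-enoate | C/C(=C\C[C@@H]1C(=O)C(I)=C2COC(C)(C)O[C@H]2[C@H]1O[C@@H](C)c3c(C(C)C)cc(C(C)C)cc3C(C)C)C(=O)OC(C)(C)C | intermediate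
19 | (2R)-2-methyloxirane | C[C@@H]1CO1 | starting material
20 | but-3-en-1-ylmagnesium bromide | C=CCC[Mg]Br | starting material
21 | (2R)-hept-6-en-2-ol | C[C@@H](O)CCCC=C | intermediate
22 | 4,4,5,5-tetramethyl-2-vinyl-1,3,2-dioxaborolane | C=CB1OC(C)(C)C(C)(C)O1 | starting material
23 | (2R,6E)-7-(4,4,5,5-tetramethyl-1,3,2-dioxaborolan-2-yl)hept-6-en-2-ol | C[C@@H](O)CCC/C=C/B1OC(C)(C)C(C)(C)O1 | intermediate
24 | tert-butyl (2E)-4-{(7S,8S,8aR)-5-[(1E,6R)-6-hydroxyhept-1-en-1-yl]-2,2-dimethyl-6-oxo-8-[(1S)-1-(2,4,6-triisopropylphenyl)ethoxy]-4,7,8,8a-tetrahydro-1,3-benzodioxin-7-yl}-2-methylbut-2-enoate | C/C(=C\C[C@@H]1C(=O)C(/C=C/CCC[C@@H](C)O)=C2COC(C)(C)O[C@H]2[C@H]1O[C@@H](C)c3c(C(C)C)cc(C(C)C)cc3C(C)C)C(=O)OC(C)(C)C | intermediate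
25 | pestallic acid O | C/C(=C\C[C@@H]1C(=O)C(/C=C/CCC[C@@H](C)O)=C(CO)[C@@H](O)[C@H]1O)C(=O)O | target

Total step count: 10. Longest linear sequence: 7 steps (steps 2, 3, 4, 5, 6, 9, 10).

Steps most likely to fail

Step 4 (Proposed new method). Three processes may defeat it. The vinyllithium may add a second time to the ketone as it forms. Enolization may stall in the trienolate geometry that cannot close, leaving time for loss of the C5 alkoxide from enolate 14 and aromatization. The auxiliary may give poor or reversed facial selectivity in the ring closure. The fallback uses known chemistry in separate, neutral steps; it sets out from 7 and 4 and comes back at 15. Ester 7 is converted with MeNH(OMe)·HCl and iPrMgCl into the N-methoxy-N-methylamide F1. Vinyllithium 11 (from 4 and t-BuLi) is added to F1 at −78 °C, and aqueous work-up releases dienone 12, which is now isolated; the chelated adduct cannot add twice. Me3SiOTf and Et3N convert 12 into the silyl trienol ether F2, whose enol ether isomers interconvert under these conditions. Heating in toluene closes F2 by thermal 6π-electrocyclization to the silyl dienol ether F3. MeLi then liberates the lithium enolate regiospecifically, and allyl bromide 9 gives 15.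

Step 9. Oxidative addition and transmetalation may be slow at the vinyl iodide, which is flanked by the carbonyl and the substituted C3. Base-promoted elimination of the C5 ether or protodeiodination could then compete. The fallback replaces the boron coupling by a Heck reaction: iodide 18 and alkene 21 are coupled directly with Pd(OAc)2, Bu4NCl and NaHCO3 in DMF at rt. It sets out from 18 (with 21) and comes back at 24; no new compound is made (F0).

Step 10. Acid may dehydrate the C5 hydroxyl β to the ketone, leading to aromatization, or isomerize the dienyl chain before the hindered benzylic ether is fully cleaved. The fallback reverses the order of the endgame so that the dienyl chain never meets strong acid. It sets out from 18 and comes back at 25. Iodide 18 is deprotected with CF3CO2H/H2O to the iodo triol acid F4. F4 is then coupled, unprotected, with boronate 23 under the conditions of step 9 to give 25 directly.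

Further compounds
F1 | step 4 | (2E)-N-methoxy-N-methyl-3-[(1S)-1-(2,4,6-triisopropylphenyl)ethoxy]prop-2-enamide | CON(C)C(=O)/C=C/O[C@@H](C)c1c(C(C)C)cc(C(C)C)cc1C(C)C
F2 | step 4 | (1E,3E)-1-(2,2-dimethyl-4H-1,3-dioxin-5-yl)-4-[(1S)-1-(2,4,6-triisopropylphenyl)ethoxy]-2-(trimethylsilyloxy)buta-1,3-diene | C[Si](C)(C)O/C(/C=C/O[C@@H](C)c1c(C(C)C)cc(C(C)C)cc1C(C)C)=C/C2=COC(C)(C)OC2
F3 | step 4 | (8S,8aR)-2,2-dimethyl-8-[(1S)-1-(2,4,6-triisopropylphenyl)ethoxy]-6-(trimethylsilyloxy)-8,8a-dihydro-4H-1,3-benzodioxine | C1=C(O[Si](C)(C)C)C=C2COC(C)(C)O[C@H]2[C@H]1O[C@@H](C)c3c(C(C)C)cc(C(C)C)cc3C(C)C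
F0 | step 9 | none | none
F4 | step 10 | (2E)-4-[(1S,5R,6S)-5,6-dihydroxy-4-(hydroxymethyl)-3-iodo-2-oxocyclohex-3-en-1-yl]-2-methylbut-2-enoic acid | C/C(=C\C[C@@H]1C(=O)C(I)=C(CO)[C@@H](O)[C@H]1O)C(=O)O
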